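The constants put growth at 43.1 /M/h against 0.366 /M/h for initiation, so at equal concentrations a living end takes up free monomer far faster than initiator does, and the three flasks differ in their time.

in all of them: free monomer 2.0 M; initiator 4.0 mM
- east: time 8.0 h
- west: time 10 h
- north-east: time 15 h

    free monomer + initiator → living end + monomer in chains (k1 = 0.366 /M/h)
    free monomer + living end → monomer in chains + living end, rate k2*[living end]*[free monomer] (k2 = 43.1 /M/h)
    free monomer + monomer in chains → side product (k3 = 0.0282 /M/h)
    monomer in chains ⇌ isomer of the product (K4 = 0.97, k4 = 0.0324 /h)

- in percentages every species weighs as the free monomer in it: one side product counts as two
- run time (east): 8.0 h

* which of the two there is more of at the end, counted by the free monomer in each, east (monomer in chains / side product)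
* which of the two there is more of at the end, counted by the free monomer in each, west (monomer in chains / side product)
* which of the two there is more of at the end, counted by the free monomer in each, north-east (monomer in chains / side product)
* amount of monomer in chains at the end, in percent of the free monomer charged, east
* amount of monomer in chains at the end, in percent of the free monomer charged, west
* amount of monomer in chains at the end, in percent of the free monomer charged, north-east

I carry one quantity, the growth rate, 0.172 /h: the growth constant times the charged initiator, which is the share of free monomer taken up per hour once each initiator has become a living end, a pseudo-first-order constant. The delay until then is about 1.37 h, one over the initiation constant times the charged free monomer, and it is shorter than the 8.0 h of east.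

I bracket east from both ends. With living ends present from the start and no losses, monomer in chains reaches 74.8%; with the clock started after the delay it reaches 68.1%, and that is my ceiling. For the floor, a rough estimate and no strict bound, I take from this ceiling the heavier losses of the undelayed curve. That curve counts as the whole charge standing in chains for 3.65 h, so the forward step to the isomer takes 11.9%. The side step takes 9.16% from the chains, and the floor is 47.1%. The delayed curve in the same two sums takes 8.69% and 7.59%, so I commit to 51.9% for east, with side product at 15.2%, less than the chains. I stop there by hand, because north-east runs 15 h, longer than the 10.5 h relaxation half-life of the isomer step, and my sums count that step forward.

The forecast names monomer in chains in each flask, at 51.6%, 55.4% and 56.9%, holding of free monomer that “most of it is gone by 10–15 h and the chains clearly outweigh the side product”; its east value stands inside my bracket.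

The simulation gives 51.2% of monomer in chains in east, 54.9% in west and 56.5% in north-east, more than side product at 13.1%, 16.0% and 19.8% in the same order. East ends with free monomer at 28.8%, where the growth rate over the time less the delay leaves 31.9%. In the neighbour of north-east charged with 0.0010 M of initiator, the growth rate falls to 0.0431 /h, which over 15 h less the delay leaves 55.6% of free monomer, and that flask holds 48.6%, with monomer in chains at 27.0%.

(Its constants are assumed; what happens was integrated by code.)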